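**Retrosynthetic overview**
1. Feature: in the oxolane ring (O1; C2 carrying the carbinol carbon C1'; C3 carrying 4-methoxyphenyl; C4 carrying OH; C5 = CH2), O1 lies between C2 and C5 and the C2 and C3 substituents are cis. Excising O1 therefore contracts the ring to a cis-disubstituted cyclobutanone with C5 as the carbonyl carbon.
2. The C4–OH, cis to both neighbours, is traced to hydride attack on the open face of a C4 ketone. The ketone comes from hydroboration–oxidation of the C4=C5 enol ether, made from the γ-lactone through its lactol, which also turns C5 into CH2.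
3. Key disconnection: O1–C2 and O1–C5, by Baeyer–Villiger ring expansion of the 2,2-dichlorocyclobutanone. The two chlorines on C4 leave C2 as the only carbon able to migrate.
4. C2–C5 and C3–C4 come from a [2+2] cycloaddition of dichloroketene to the Z alkene ArCH=CH–CH(OTBS)Ar'. C1', the only source of chirality, is set by catalytic asymmetric alkynylation of 3,4-dimethoxybenzaldehyde.
5. Ring order: cyclobutane (step 4), then the oxolane by one-atom expansion (step 5). The oxolane is not reopened afterwards.

Key step: step 5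

The atom labels O1, C2, C3, C4, C5 and C1' are those of the target oxolane and are kept for all intermediates.

Assumption (step 1): (S)-BINOL/Ti(OiPr)4 is taken to send the alkynylzinc to the Si face of the aromatic aldehyde, which gives (R)-4. The configuration is to be checked on 4, and the antipodal ligand is equally available.

Assumption (step 4): the ketene is taken to add to the alkene face anti to the silyloxy group of the A(1,3)-locked conformer of 6.

Design remarks:
- The chlorines serve only as regiocontrol elements and are then removed.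
- Displacing a C4 chloride of the lactone with a carboxylate is not used. Chloride and carboxylate would epimerise the α-chloro lactone, and the cis chloride, attacked from the open face, would drain the mixture to the unwanted trans C4–O isomer.
- Silane/Lewis acid reduction of the lactol is not used, because the 3,4-dimethoxybenzylic C1'–O bond would ionise under such conditions.

**Route**

Step 1
Reactants: 1 3,4-dimethoxybenzaldehyde; 2 4-ethynylanisole
Product: 4 (R)-1-(3,4-dimethoxyphenyl)-3-(4-methoxyphenyl)prop-2-yn-1-ol, via alkynyl(ethyl)zinc 3 (not isolated)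
Conditions: 2, Et2Zn, toluene, reflux; then (S)-BINOL (20 mol %), Ti(OiPr)4 (50 mol %), Et2O, rt; then 1, rt; aq NH4Cl
Reagents that add atoms: diethylzinc, CC[Zn]CC (ethylzinc unit of 3 only)
Why: BINOL–Ti(OiPr)4-catalysed asymmetric addition of an alkynylzinc to an aldehyde, a reaction type suited to pairing aryl acetylenes with aromatic aldehydes; the chiral titanium complex should shield the Re face of 1 so that the alkynyl group of 3 enters from the Si face and sets C1' as R.

Step 2
Reactants: 4 (R)-propargylic alcohol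
Product: 5 (R)-tert-butyl{[1-(3,4-dimethoxyphenyl)-3-(4-methoxyphenyl)prop-2-yn-1-yl]oxy}dimethylsilane
Conditions: TBSCl, imidazole, DMF, rt
Reagents that add atoms: tert-butyldimethylsilyl chloride, CC(C)(C)[Si](C)(C)Cl
Why: Imidazole-promoted O-silylation of a secondary alcohol, which leaves C1' untouched and installs a bulky, weakly nucleophilic ether oxygen that resists acylation by the ketene in step 4.

Step 3
Reactants: 5 (R)-propargylic TBS ether
Product: 6 tert-butyl{[(1S,2Z)-1-(3,4-dimethoxyphenyl)-3-(4-methoxyphenyl)prop-2-en-1-yl]oxy}dimethylsilane (C1' spatially unchanged; the descriptor changes by priority only)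
Conditions: H2 (1 atm), Pd/CaCO3 poisoned with Pb(OAc)2, quinoline, EtOAc, rt, stopped after one equivalent of H2
Reagents that add atoms: none
Why: Lindlar semihydrogenation: syn addition of H2 on the lead- and quinoline-poisoned palladium surface gives the Z alkene and stops there, and the neutral medium leaves the benzylic C1'–O bond intact.

Step 4
Reactants: 6 (1S,2Z)-alkene; 7 trichloroacetyl chloride
Product: 9 (3R,4S)-4-[(S)-(tert-butyldimethylsilyloxy)(3,4-dimethoxyphenyl)methyl]-2,2-dichloro-3-(4-methoxyphenyl)cyclobutan-1-one (cis-3,4), via dichloroketene 8 (not isolated)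
Conditions: 7 (slow addition), Zn–Cu couple, DME, Et2O, 0 °C to rt; filtration, aq NaHCO3 wash, used crude
Reagents that add atoms: none
Why: Thermal ketene–alkene [2+2] cycloaddition with 8 made in the flask by zinc dechlorination of 7: the carbonyl carbon of 8 bonds to C2 and the CCl2 carbon to the benzylic C3, where the 4-methoxyphenyl group carries the developing positive charge, the suprafacial addition turns the Z geometry into the cis C2/C3 pair, and A(1,3) strain holds C1'–H in the alkene plane next to the aryl group so that the ketene should enter anti to the bulky, electron-rich OTBS group (the sense seen in osmylation and peracid epoxidation of Z-allylic silyl ethers), which sets both new centres (3R,4S in 9), while DME ties up ZnCl2 and so protects the allylic, benzylic silyl ether.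

Step 5
Reactants: 9 cis-dichlorocyclobutanone
Product: 11 (4S,5S)-5-[(R)-(tert-butyldimethylsilyloxy)(3,4-dimethoxyphenyl)methyl]-3,3-dichloro-4-(4-methoxyphenyl)oxolan-2-one (cis-4,5), via Criegee adduct 10 (not isolated)
Conditions: mCPBA, NaHCO3, CH2Cl2, 0 °C to rt
Reagents that add atoms: 3-chloroperbenzoic acid, OOC(=O)c1cccc(Cl)c1
Why: Nucleophilic attack of mCPBA on C5, whose electrophilicity is raised by ring strain and by the neighbouring CCl2 group, makes the O1–C5 bond and gives the tetrahedral peroxy hemiketal 10, in which the C2–C5 bond antiperiplanar to O–O shifts to the proximal peroxide oxygen as 3-chlorobenzoate departs, making O1–C2. The closest known reaction type is the Baeyer–Villiger oxidation of α,α-dichlorocyclobutanones obtained from dichloroketene–alkene cycloadducts. The five-membered ring is formed by a 1,2-shift that enlarges the four-membered ring by one atom, so no exo or endo cyclisation mode applies, and relief of cyclobutanone strain drives the step. No stereocentre is created: the concerted shift keeps the configuration of the migrating C2, and C3 and C1' are spectators, so the cis C2/C3 pair of 9 passes into 11. The selectivity needed is regiochemical, migration of C2 and not of C4, and the two chlorines secure it because they deny C4 the partial positive charge that a migrating carbon must carry, whereas C2 is an ordinary secondary carbon. Chemoselectivity over the two electron-rich arenes rests on the fast reaction of the activated ketone at low temperature, and solid NaHCO3 keeps the liberated acid from cleaving the benzylic silyl ether or epimerising C2.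

Step 6
Reactants: 11 dichlorolactone
Product: 13 (4S,5S)-5-[(R)-(tert-butyldimethylsilyloxy)(3,4-dimethoxyphenyl)methyl]-4-(4-methoxyphenyl)oxolan-2-one, via monochlorolactone 12 (not isolated)
Conditions: Zn–Cu couple, NH4Cl, MeOH, rt
Reagents that add atoms: none
Why: Zinc-mediated reductive dehalogenation of an α-halo carbonyl compound: each C4–Cl bond is reduced to a zinc enolate that NH4Cl protonates (11 to 12 to 13), the nearly neutral medium spares the silyl ether, and C3, C2 and C1' are not acidic and keep their configuration.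

Step 7
Reactants: 13 γ-lactone
Product: 14 (4S,5S)-5-[(R)-(tert-butyldimethylsilyloxy)(3,4-dimethoxyphenyl)methyl]-4-(4-methoxyphenyl)oxolan-2-ol (anomer mixture at C5 of the target numbering)
Conditions: i-Bu2AlH, CH2Cl2, −78 °C; aq potassium sodium tartrate
Reagents that add atoms: none
Why: Partial reduction of a γ-lactone with i-Bu2AlH, which stops at the tetrahedral aluminium hemiacetal at −78 °C and gives the lactol on work-up; the new centre is an anomer mixture and is removed in step 8.

Step 8
Reactants: 14 lactol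
Product: 16 (2S,3S)-2-[(R)-(tert-butyldimethylsilyloxy)(3,4-dimethoxyphenyl)methyl]-3-(4-methoxyphenyl)-2,3-dihydrofuran, via anomeric mesylate 15 (not isolated)
Conditions: MsCl, Et3N, CH2Cl2, −40 °C to reflux; basic alumina
Reagents that add atoms: methanesulfonyl chloride, CS(=O)(=O)Cl (mesyl group of 15 only)
Why: Dehydration of a lactol through its anomeric sulfonate: 15 ionises with help from O1 and loses a C4 proton to Et3N, a known way to 2,3-dihydrofurans that runs under basic conditions and so avoids the Lewis acids that would ionise the C1'–O bond.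

Step 9
Reactants: 16 dihydrofuran
Product: 18 (3R,4R,5S)-5-[(R)-(tert-butyldimethylsilyloxy)(3,4-dimethoxyphenyl)methyl]-4-(4-methoxyphenyl)oxolan-3-ol (C4–OH trans to the aryl group), via C4 alkylborane 17 (not isolated)
Conditions: BH3·THF, THF, 0 °C; then NaOH, H2O2, 0 °C to rt
Reagents that add atoms: hydrogen peroxide, OO (oxygen on C4); borane–THF, [BH3-][O+]1CCCC1 (boron of 17 only)
Why: Hydroboration–oxidation of a cyclic enol ether: polarisation by O1 sends boron to C4 and hydrogen to C5 (now CH2), the borane approaches anti to the C3 aryl group and the C2 side chain, and oxidation with retention gives the trans alcohol, whose C4 configuration does not matter because step 10 erases it.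

Step 10
Reactants: 18 trans alcohol
Product: 19 (4S,5S)-5-[(R)-(tert-butyldimethylsilyloxy)(3,4-dimethoxyphenyl)methyl]-4-(4-methoxyphenyl)oxolan-3-one
Conditions: Dess–Martin periodinane, NaHCO3, CH2Cl2, 0 °C to rt; used without chromatography
Reagents that add atoms: none
Why: Dess–Martin oxidation of a secondary alcohol, chosen because the buffered, nearly neutral medium and the short reaction time give the α-aryl ketone little chance to enolise towards C3.

Step 11
Reactants: 19 C4 ketone
Product: 20 (3S,4R,5S)-5-[(R)-(tert-butyldimethylsilyloxy)(3,4-dimethoxyphenyl)methyl]-4-(4-methoxyphenyl)oxolan-3-ol (all-cis)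
Conditions: LiBH(s-Bu)3, THF, −78 °C; H2O
Reagents that add atoms: none
Why: Sterically controlled ketone reduction with a bulky trialkylborohydride, as in the conversion of 2-substituted cyclopentanones into cis alcohols: hydride reaches C4 only from the face opposite the C3 aryl group and the C2 side chain, which places the new hydroxyl on their face and sets C4 as S.

Step 12
Reactants: 20 all-cis silyl ether
Product: 21 (3S,4R,5S)-5-[(R)-(3,4-dimethoxyphenyl)(hydroxy)methyl]-4-(4-methoxyphenyl)oxolan-3-ol (target CNP0350816.1)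
Conditions: Bu4NF, THF, 0 °C to rt
Reagents that add atoms: none
Why: Fluoride-induced cleavage of the silyl ether, driven by the strong Si–F bond; no stereocentre is involved and the diol carries no base-sensitive group.

**Compound list**
1 | 3,4-dimethoxybenzaldehyde | COc1ccc(C=O)cc1OC | starting material
2 | 4-ethynylanisole | COc1ccc(C#C)cc1 | starting material
3 | ethyl[(4-methoxyphenyl)ethynyl]zinc (not isolated) | CC[Zn]C#Cc1ccc(OC)cc1 | intermediate
4 | (R)-1-(3,4-dimethoxyphenyl)-3-(4-methoxyphenyl)prop-2-yn-1-ol | COc1ccc(C#C[C@H](O)c2ccc(OC)c(OC)c2)cc1 | intermediate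
5 | (R)-tert-butyl{[1-(3,4-dimethoxyphenyl)-3-(4-methoxyphenyl)prop-2-yn-1-yl]oxy}dimethylsilane | COc1ccc(C#C[C@H](O[Si](C)(C)C(C)(C)C)c2ccc(OC)c(OC)c2)cc1 | intermediate
6 | tert-butyl{[(1S,2Z)-1-(3,4-dimethoxyphenyl)-3-(4-methoxyphenyl)prop-2-en-1-yl]oxy}dimethylsilane | COc1ccc(/C=C\[C@H](O[Si](C)(C)C(C)(C)C)c2ccc(OC)c(OC)c2)cc1 | intermediate
7 | trichloroacetyl chloride | O=C(Cl)C(Cl)(Cl)Cl | starting material
8 | dichloroketene (not isolated) | ClC(Cl)=C=O | intermediate
9 | (3R,4S)-4-[(S)-(tert-butyldimethylsilyloxy)(3,4-dimethoxyphenyl)methyl]-2,2-dichloro-3-(4-methoxyphenyl)cyclobutan-1-one | COc1ccc([C@H]2[C@@H]([C@H](O[Si](C)(C)C(C)(C)C)c3ccc(OC)c(OC)c3)C(=O)C2(Cl)Cl)cc1 | intermediate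
10 | Criegee adduct of 9 and mCPBA, the 1-hydroxycyclobutyl 3-chloroperbenzoate, C5 undefined (not isolated) | COc1ccc([C@H]2[C@@H]([C@H](O[Si](C)(C)C(C)(C)C)c3ccc(OC)c(OC)c3)C(O)(OOC(=O)c3cccc(Cl)c3)C2(Cl)Cl)cc1 | intermediate
11 | (4S,5S)-5-[(R)-(tert-butyldimethylsilyloxy)(3,4-dimethoxyphenyl)methyl]-3,3-dichloro-4-(4-methoxyphenyl)oxolan-2-one | COc1ccc([C@H]2[C@@H]([C@H](O[Si](C)(C)C(C)(C)C)c3ccc(OC)c(OC)c3)OC(=O)C2(Cl)Cl)cc1 | intermediate
12 | (4S,5S)-5-[(R)-(tert-butyldimethylsilyloxy)(3,4-dimethoxyphenyl)methyl]-3-chloro-4-(4-methoxyphenyl)oxolan-2-one, chloride epimers (not isolated) | COc1ccc([C@H]2[C@@H]([C@H](O[Si](C)(C)C(C)(C)C)c3ccc(OC)c(OC)c3)OC(=O)C2Cl)cc1 | intermediate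
13 | (4S,5S)-5-[(R)-(tert-butyldimethylsilyloxy)(3,4-dimethoxyphenyl)methyl]-4-(4-methoxyphenyl)oxolan-2-one | COc1ccc([C@H]2[C@@H]([C@H](O[Si](C)(C)C(C)(C)C)c3ccc(OC)c(OC)c3)OC(=O)C2)cc1 | intermediate
14 | (4S,5S)-5-[(R)-(tert-butyldimethylsilyloxy)(3,4-dimethoxyphenyl)methyl]-4-(4-methoxyphenyl)oxolan-2-ol, anomer mixture | COc1ccc([C@H]2[C@@H]([C@H](O[Si](C)(C)C(C)(C)C)c3ccc(OC)c(OC)c3)OC(O)C2)cc1 | intermediate
15 | anomeric methanesulfonate of 14 (not isolated) | COc1ccc([C@H]2[C@@H]([C@H](O[Si](C)(C)C(C)(C)C)c3ccc(OC)c(OC)c3)OC(OS(C)(=O)=O)C2)cc1 | intermediate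
16 | (2S,3S)-2-[(R)-(tert-butyldimethylsilyloxy)(3,4-dimethoxyphenyl)methyl]-3-(4-methoxyphenyl)-2,3-dihydrofuran | COc1ccc([C@H]2[C@@H]([C@H](O[Si](C)(C)C(C)(C)C)c3ccc(OC)c(OC)c3)OC=C2)cc1 | intermediate
17 | C4 alkylborane from 16, BH2 trans to the aryl group (not isolated) | COc1ccc([C@H]2[C@@H]([C@H](O[Si](C)(C)C(C)(C)C)c3ccc(OC)c(OC)c3)OC[C@@H]2B)cc1 | intermediate
18 | (3R,4R,5S)-5-[(R)-(tert-butyldimethylsilyloxy)(3,4-dimethoxyphenyl)methyl]-4-(4-methoxyphenyl)oxolan-3-ol | COc1ccc([C@H]2[C@@H]([C@H](O[Si](C)(C)C(C)(C)C)c3ccc(OC)c(OC)c3)OC[C@@H]2O)cc1 | intermediate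
19 | (4S,5S)-5-[(R)-(tert-butyldimethylsilyloxy)(3,4-dimethoxyphenyl)methyl]-4-(4-methoxyphenyl)oxolan-3-one | COc1ccc([C@H]2[C@@H]([C@H](O[Si](C)(C)C(C)(C)C)c3ccc(OC)c(OC)c3)OCC2=O)cc1 | intermediate
20 | (3S,4R,5S)-5-[(R)-(tert-butyldimethylsilyloxy)(3,4-dimethoxyphenyl)methyl]-4-(4-methoxyphenyl)oxolan-3-ol | COc1ccc([C@H]2[C@@H]([C@H](O[Si](C)(C)C(C)(C)C)c3ccc(OC)c(OC)c3)OC[C@H]2O)cc1 | intermediate
21 | (3S,4R,5S)-5-[(R)-(3,4-dimethoxyphenyl)(hydroxy)methyl]-4-(4-methoxyphenyl)oxolan-3-ol | COc1ccc([C@H]2[C@@H]([C@H](O)c3ccc(OC)c(OC)c3)OC[C@H]2O)cc1 | target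

Total step count: 12
Longest linear sequence: 12 steps (from 1 or 2 to 21; 7 enters in step 4)

**Steps most likely to fail**

Step 4. The ketene may add mainly to the other alkene face, anti to the 3,4-dimethoxyphenyl group instead of anti to OTBS. A stepwise course through the 4-methoxybenzylic cation could also erode the cis relationship.

The fallback sets out from 1 and 2 and comes back at 13. It uses the carbinol centre in its antipodal form as a relay and inverts it once the ring centres are in place.
- (R)-BINOL in the alkynylation gives (S)-1-(3,4-dimethoxyphenyl)-3-(4-methoxyphenyl)prop-2-yn-1-ol F1.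
- Silylation gives the (S)-propargylic TBS ether F2, and semihydrogenation gives the (1R,2Z)-alkene F3.
- Addition of 8 anti to the aryl group then gives the C1'-epimeric dichlorocyclobutanone F4, which has the required C2 and C3.
- Baeyer–Villiger oxidation through the C1'-epimeric Criegee adduct F5 gives the C1'-epimeric dichlorolactone F6.
- Zn–Cu couple with NH4Cl in MeOH leads through the C1'-epimeric monochlorolactone F7 to the C1'-epimeric lactone F8.
- Bu4NF buffered with AcOH frees the (S)-carbinol lactone F9.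
- Mitsunobu inversion (4-nitrobenzoic acid, PPh3, DIAD) gives the (R)-4-nitrobenzoate F10. This is a known way of interconverting the diastereomers of electron-rich 1-aryl-2-oxy carbinols.
- Methanolysis with K2CO3 in MeOH at 0 °C gives the (R)-carbinol lactone F11, and TBSCl with imidazole returns 13.

Step 10 (together with step 11). The α-aryl ketone may enolise towards C3 during oxidation, handling or hydride addition. This would epimerise C3 to the trans C2/C3 series or open the ring by β-elimination of O1.

The fallback sets out from 18 and comes back at 20, and it replaces the redox inversion by an SN2 inversion that never passes through a ketone. Mitsunobu reaction of 18 with 4-nitrobenzoic acid, PPh3 and DIAD gives the inverted C4 4-nitrobenzoate F12, and K2CO3 in MeOH cleaves the ester to 20.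

Step 5. Peracid addition to the carbonyl, flanked by CCl2 and by the branched C2 substituent, may be slow. Base-induced cleavage of the dichloroketone, epimerisation at C2 or oxidation of the arenes could then compete.

The fallback sets out from 9 and comes back at 13. It removes the chlorines first and lets substitution, not halogen, steer the migration.
- Zn–Cu couple with NH4Cl in MeOH takes 9 through the monochlorocyclobutanone F13 to the chlorine-free cis-cyclobutanone F14.
- This ketone is less hindered and tolerates base.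
- Its Baeyer–Villiger oxidation with mCPBA and NaHCO3 runs through the Criegee adduct F15.
- The secondary C2 migrates in preference to the C4 methylene, which gives 13 directly.

**Further compounds**
F1 | step 4 | (S)-1-(3,4-dimethoxyphenyl)-3-(4-methoxyphenyl)prop-2-yn-1-ol | COc1ccc(C#C[C@@H](O)c2ccc(OC)c(OC)c2)cc1
F2 | step 4 | (S)-tert-butyl{[1-(3,4-dimethoxyphenyl)-3-(4-methoxyphenyl)prop-2-yn-1-yl]oxy}dimethylsilane | COc1ccc(C#C[C@@H](O[Si](C)(C)C(C)(C)C)c2ccc(OC)c(OC)c2)cc1
F3 | step 4 | tert-butyl{[(1R,2Z)-1-(3,4-dimethoxyphenyl)-3-(4-methoxyphenyl)prop-2-en-1-yl]oxy}dimethylsilane | COc1ccc(/C=C\[C@@H](O[Si](C)(C)C(C)(C)C)c2ccc(OC)c(OC)c2)cc1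
F4 | step 4 | (3R,4S)-4-[(R)-(tert-butyldimethylsilyloxy)(3,4-dimethoxyphenyl)methyl]-2,2-dichloro-3-(4-methoxyphenyl)cyclobutan-1-one | COc1ccc([C@H]2[C@@H]([C@@H](O[Si](C)(C)C(C)(C)C)c3ccc(OC)c(OC)c3)C(=O)C2(Cl)Cl)cc1
F5 | step 4 | Criegee adduct of F4 and mCPBA (not isolated) | COc1ccc([C@H]2[C@@H]([C@@H](O[Si](C)(C)C(C)(C)C)c3ccc(OC)c(OC)c3)C(O)(OOC(=O)c3cccc(Cl)c3)C2(Cl)Cl)cc1
F6 | step 4 | (4S,5S)-5-[(S)-(tert-butyldimethylsilyloxy)(3,4-dimethoxyphenyl)methyl]-3,3-dichloro-4-(4-methoxyphenyl)oxolan-2-one | COc1ccc([C@H]2[C@@H]([C@@H](O[Si](C)(C)C(C)(C)C)c3ccc(OC)c(OC)c3)OC(=O)C2(Cl)Cl)cc1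
F7 | step 4 | (4S,5S)-5-[(S)-(tert-butyldimethylsilyloxy)(3,4-dimethoxyphenyl)methyl]-3-chloro-4-(4-methoxyphenyl)oxolan-2-one, chloride epimers (not isolated) | COc1ccc([C@H]2[C@@H]([C@@H](O[Si](C)(C)C(C)(C)C)c3ccc(OC)c(OC)c3)OC(=O)C2Cl)cc1
F8 | step 4 | (4S,5S)-5-[(S)-(tert-butyldimethylsilyloxy)(3,4-dimethoxyphenyl)methyl]-4-(4-methoxyphenyl)oxolan-2-one | COc1ccc([C@H]2[C@@H]([C@@H](O[Si](C)(C)C(C)(C)C)c3ccc(OC)c(OC)c3)OC(=O)C2)cc1
F9 | step 4 | (4S,5S)-5-[(S)-(3,4-dimethoxyphenyl)(hydroxy)methyl]-4-(4-methoxyphenyl)oxolan-2-one | COc1ccc([C@H]2[C@@H]([C@@H](O)c3ccc(OC)c(OC)c3)OC(=O)C2)cc1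
F10 | step 4 | (R)-(3,4-dimethoxyphenyl)[(2S,3S)-3-(4-methoxyphenyl)-5-oxooxolan-2-yl]methyl 4-nitrobenzoate | COc1ccc([C@H]2[C@@H]([C@H](OC(=O)c4ccc([N+](=O)[O-])cc4)c3ccc(OC)c(OC)c3)OC(=O)C2)cc1
F11 | step 4 | (4S,5S)-5-[(R)-(3,4-dimethoxyphenyl)(hydroxy)methyl]-4-(4-methoxyphenyl)oxolan-2-one | COc1ccc([C@H]2[C@@H]([C@H](O)c3ccc(OC)c(OC)c3)OC(=O)C2)cc1
F12 | step 10 | (3S,4R,5S)-5-[(R)-(tert-butyldimethylsilyloxy)(3,4-dimethoxyphenyl)methyl]-4-(4-methoxyphenyl)oxolan-3-yl 4-nitrobenzoate | COc1ccc([C@H]2[C@@H]([C@H](O[Si](C)(C)C(C)(C)C)c3ccc(OC)c(OC)c3)OC[C@H]2OC(=O)c4ccc([N+](=O)[O-])cc4)cc1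
F13 | step 5 | (3R,4S)-4-[(S)-(tert-butyldimethylsilyloxy)(3,4-dimethoxyphenyl)methyl]-2-chloro-3-(4-methoxyphenyl)cyclobutan-1-one, chloride epimers (not isolated) | COc1ccc([C@H]2[C@@H]([C@H](O[Si](C)(C)C(C)(C)C)c3ccc(OC)c(OC)c3)C(=O)C2Cl)cc1
F14 | step 5 | (2S,3R)-2-[(S)-(tert-butyldimethylsilyloxy)(3,4-dimethoxyphenyl)methyl]-3-(4-methoxyphenyl)cyclobutan-1-one | COc1ccc([C@H]2[C@@H]([C@H](O[Si](C)(C)C(C)(C)C)c3ccc(OC)c(OC)c3)C(=O)C2)cc1
F15 | step 5 | Criegee adduct of F14 and mCPBA (not isolated) | COc1ccc([C@H]2[C@@H]([C@H](O[Si](C)(C)C(C)(C)C)c3ccc(OC)c(OC)c3)C(O)(OOC(=O)c3cccc(Cl)c3)C2)cc1
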